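Numbering as in spiro[5.5]undecane: ring A = C1(OH)(CH3)–C2–C3(Br)–C4–C5(CH3)2–C6, ring B = C6–C7=C8–C9(=CHBr)–C10–C11.
Retrosynthetic cuts, in order: C3–Br (SN2 on an axial C3 alcohol), C3–H (reduction of a C3 ketone), C1–CH3 (methyl addition to a C1 ketone), C9=CHBr (Wittig on a C9 enone), the C10/C11 hydrogens (back to a cross-conjugated dienone), then the C5–C6 bond of ring A, and last the bond from C1 to the arene.
Enabling feature: the spiro carbon C6 is para to C9 within ring B and lies in ring A between the oxygen-bearing C1 and the fully substituted C5. Ring B can therefore be a para-oxygenated benzene ring and ring A a 2,2-dimethylcyclopentanol whose CMe2 carbon shifts from the carbinol carbon to the oxidised para carbon.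
Forward order: 2,2-dimethylcyclopentanone → (R)-4-silyloxy ketone → 1-(4-hydroxyphenyl)cyclopentanol → oxidative dearomatisation with 1,2-shift (six-membered ring A, the spiro centre and the dienone form of ring B in one operation) → desymmetrising 1,4-reduction → bromomethylenation → methyl addition → oxidation, reduction and bromination at C3.
Stereochemistry: C3–O from a ligand-controlled conjugate borylation; C6 from a ligand-controlled copper hydride desymmetrisation of the dienone; C1 from equatorial methyl delivery on the chair locked by the equatorial C3 silyloxy group; the final C3 from a chelation-controlled ketone reduction (hydroxyl cis to C1–OH) followed by SN2 inversion; the C9=CHBr geometry from the Wittig step with separation of the geometric isomers.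

Key step: step 5

Assumption: compounds 1 and 6, both antipodes of the two chiral bisphosphines and all reagents are purchased; in steps 2 and 6 the ligand antipode used is the one that delivers the configuration drawn.

Step 1
Reactants: 1 2,2-dimethylcyclopentan-1-one
Product: 2 5,5-dimethylcyclopent-2-en-1-one
Conditions: IBX (1.5 equiv), DMSO/toluene, 70 °C
Reagents that add atoms: none
Why: IBX α,β-dehydrogenation of the ketone can only engage the single CH2–CH2 flank because the other α-carbon is quaternary, so one enone should form and no stereocentre is involved.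

Step 2
Reactants: 2 5,5-dimethylcyclopent-2-en-1-one
Product: 4 (R)-4-hydroxy-2,2-dimethylcyclopentan-1-one, via boryl ketone 3 (not isolated)
Conditions: CuCl (3 mol %), NaOtBu (5 mol %), chiral bisphosphine (QuinoxP* or Josiphos type), B2pin2, MeOH, THF, rt; then NaBO3·4H2O, THF/H2O, rt
Reagents that add atoms: bis(pinacolato)diboron, CC1(C)OB(OC1(C)C)B1OC(C)(C)C(C)(C)O1 (boryl group of 3); sodium perborate (NaBO3·4H2O), [Na+].[Na+].O[B-]1(O)OO[B-](O)(O)OO1 (oxygen of 4)
Why: Copper-catalysed enantioselective conjugate borylation of the cyclic enone sets the carbinol carbon (the later C3) under ligand control of the boryl–copper face selection, and the C–B bond is then oxidised with retention to the β-hydroxy ketone.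

Step 3
Reactants: 4 (R)-4-hydroxy-2,2-dimethylcyclopentan-1-one
Product: 5 (R)-4-[(tert-butyldimethylsilyl)oxy]-2,2-dimethylcyclopentan-1-one
Conditions: TBSCl, imidazole, DMF, rt
Reagents that add atoms: tert-butyldimethylsilyl chloride, CC(C)(C)[Si](C)(C)Cl
Why: Standard silylation of a secondary alcohol under mildly basic conditions that should not trigger β-elimination of the β-hydroxy ketone; the stereocentre is untouched.

Step 4
Reactants: 5 (R)-4-[(tert-butyldimethylsilyl)oxy]-2,2-dimethylcyclopentan-1-one; 6 (4-bromophenoxy)(tert-butyl)dimethylsilane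
Product: 9 4-[(1R,4R)-4-[(tert-butyldimethylsilyl)oxy]-1-hydroxy-2,2-dimethylcyclopentyl]phenol, via aryllithium 7 (not isolated), via bis-silyl ether 8 (not isolated)
Conditions: 6, n-BuLi, THF, −78 °C; then 5, −78 → −20 °C; aq NH4Cl; then K2CO3, MeOH, 0 °C
Reagents that add atoms: n-butyllithium, [Li]CCCC (lithium of 7)
Why: Bromine–lithium exchange and 1,2-addition of the aryllithium to the ketone are followed by chemoselective methanolysis of the aryl silyl ether, which cleaves far faster than the alkyl silyl ether; attack anti to the silyloxy group should give mainly the epimer drawn, but the carbinol configuration is irrelevant because step 5 destroys it.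

Step 5
Reactants: 9 4-[(1R,4R)-4-[(tert-butyldimethylsilyl)oxy]-1-hydroxy-2,2-dimethylcyclopentyl]phenol
Product: 10 (R)-3-[(tert-butyldimethylsilyl)oxy]-5,5-dimethylspiro[5.5]undeca-7,10-diene-1,9-dione
Conditions: PhI(OAc)2 (1.1 equiv), (CF3)2CHOH, 0 °C, 10 min
Reagents that add atoms: none
Why: PhI(OAc)2 oxidises the phenol to a phenoxenium-type cation with the positive charge on the para carbon (the future spiro carbon C6), and the cyclopentanol ring bond from the carbinol carbon to the CMe2 carbon, aligned with the aromatic π-system, shifts to that carbon as the carbinol oxygen lone pair pushes in and the hydroxyl proton is lost. The closest known reaction type is the oxidative dearomatisation of para-(1-hydroxycycloalkyl)phenols with concomitant semipinacol (Wagner–Meerwein-type) 1,2-alkyl shift in fluorinated alcohols. Ring A is closed by ring expansion of the five-membered carbocycle (the C5–C6 bond forms by a suprafacial 1,2-shift as the old bond from C5 to the carbinol carbon breaks, not by an end-to-end cyclisation), while ring B is not closed but converted from the benzene ring into the cross-conjugated dienone. No new stereocentre results: C6 carries two constitutionally identical enone arms and the carbinol stereocentre becomes the C1 carbonyl, so both carbinol epimers of 9 converge on 10 and the C3 silyloxy stereocentre is untouched. The step needs migration of the quaternary CMe2 carbon and not of the ring CH2 carbon, which the higher migratory aptitude of the more substituted carbon and the inductive deactivation of the CH2 arm by the β-silyloxy group should secure; it also needs the shift to outrun capture of the cation, which the non-nucleophilic, cation-stabilising solvent should favour.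

Step 6
Reactants: 10 (R)-3-[(tert-butyldimethylsilyl)oxy]-5,5-dimethylspiro[5.5]undeca-7,10-diene-1,9-dione
Product: 12 (3R,6S)-3-[(tert-butyldimethylsilyl)oxy]-5,5-dimethylspiro[5.5]undec-7-ene-1,9-dione, via silyl dienol ether 11 (not isolated)
Conditions: Cu(OAc)2 (5 mol %), DTBM-SEGPHOS (5 mol %), (MeO)2MeSiH, toluene, 0 °C; then 10% aq citric acid, THF, 0 °C
Reagents that add atoms: dimethoxy(methyl)silane, CO[SiH](C)OC (silyl group of 11)
Why: Ligand-controlled copper hydride 1,4-reduction (enantioselective desymmetrisation of 4,4-disubstituted cyclohexadienones) should reduce only the enone arm trans to the C3 silyloxy group: the two β-carbons are told apart through the very different groups flanking C6 (the C1 carbonyl against the C5 CMe2), the remote C3 centre should not override the catalyst, and the silyl dienol ether 11 resists a second reduction, which sets C6.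

Step 7
Reactants: 12 (3R,6S)-3-[(tert-butyldimethylsilyl)oxy]-5,5-dimethylspiro[5.5]undec-7-ene-1,9-dione
Product: 13 (3R,6S,9Z)-9-(bromomethylidene)-3-[(tert-butyldimethylsilyl)oxy]-5,5-dimethylspiro[5.5]undec-7-en-1-one
Conditions: Ph3P+CH2Br Br−, KOtBu, THF, −78 °C; then 12, −78 → 0 °C; chromatography on AgNO3-doped silica
Reagents that add atoms: (bromomethyl)triphenylphosphonium bromide, BrC[P+](c1ccccc1)(c1ccccc1)c1ccccc1.[Br-]
Why: Wittig bromomethylenation should attack only the unhindered C9 enone carbonyl (the C1 ketone is shielded by the adjacent spiro carbon); little intrinsic bias between the C8–H and C10–H2 flanks is expected, so the 9Z isomer (bromine on the side of C8) is isolated by chromatography from its 9E isomer.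

Step 8
Reactants: 13 (3R,6S,9Z)-9-(bromomethylidene)-3-[(tert-butyldimethylsilyl)oxy]-5,5-dimethylspiro[5.5]undec-7-en-1-one
Product: 14 (1S,3R,6S,9Z)-9-(bromomethylidene)-3-[(tert-butyldimethylsilyl)oxy]-1,5,5-trimethylspiro[5.5]undec-7-en-1-ol
Conditions: CeCl3, MeLi, THF, −78 °C; then 13, −78 → −40 °C; aq NH4Cl
Reagents that add atoms: methyllithium, [Li]C
Why: Organocerium 1,2-addition to the hindered, enolisable ketone: in the chair with the C3 silyloxy group equatorial the axial C5 methyl blocks axial attack, so methyl should enter equatorially and leave the new hydroxyl axial, trans to the silyloxy group and anti to the axial C7 arm, which is the C1 configuration of the target; the vinyl bromide should be inert to the weakly basic reagent at low temperature.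

Step 9
Reactants: 14 (1S,3R,6S,9Z)-9-(bromomethylidene)-3-[(tert-butyldimethylsilyl)oxy]-1,5,5-trimethylspiro[5.5]undec-7-en-1-ol
Product: 15 (1S,3R,6S,9Z)-9-(bromomethylidene)-1,5,5-trimethylspiro[5.5]undec-7-ene-1,3-diol
Conditions: Bu4NF, THF, 0 °C → rt; aq NH4Cl
Reagents that add atoms: none
Why: Fluoride desilylation of the secondary silyl ether; no stereocentre is affected and the bromodiene is stable to fluoride.

Step 10
Reactants: 15 (1S,3R,6S,9Z)-9-(bromomethylidene)-1,5,5-trimethylspiro[5.5]undec-7-ene-1,3-diol
Product: 16 (1S,6S,9Z)-9-(bromomethylidene)-1-hydroxy-1,5,5-trimethylspiro[5.5]undec-7-en-3-one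
Conditions: Dess–Martin periodinane, NaHCO3, CH2Cl2, 0 °C → rt
Reagents that add atoms: none
Why: Dess–Martin oxidation converts only the secondary alcohol (the tertiary one cannot be oxidised), and the buffered, non-basic medium should avoid retro-aldol cleavage or dehydration of the tertiary β-hydroxy ketone.

Step 11
Reactants: 16 (1S,6S,9Z)-9-(bromomethylidene)-1-hydroxy-1,5,5-trimethylspiro[5.5]undec-7-en-3-one
Product: 17 (1S,3S,6S,9Z)-9-(bromomethylidene)-1,5,5-trimethylspiro[5.5]undec-7-ene-1,3-diol
Conditions: Et2BOMe, THF/MeOH (4:1), −78 °C; NaBH4, −78 °C; AcOH, then MeOH co-evaporation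
Reagents that add atoms: none
Why: Narasaka–Prasad reduction: the boron chelate ties the axial C1 oxygen to the C3 carbonyl and external hydride should attack from the face opposite the boron bridge (also the only face not blocked by the syn-axial hydroxyl and methyl), giving the cis-1,3-diol with the C3 hydroxyl axial.

Step 12
Reactants: 17 (1S,3S,6S,9Z)-9-(bromomethylidene)-1,5,5-trimethylspiro[5.5]undec-7-ene-1,3-diol
Product: 18 (1S,3R,6S,9Z)-3-bromo-9-(bromomethylidene)-1,5,5-trimethylspiro[5.5]undec-7-en-1-ol
Conditions: CBr4, PPh3, 2,6-lutidine, CH2Cl2, 0 °C → rt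
Reagents that add atoms: carbon tetrabromide, BrC(Br)(Br)Br
Why: Appel bromination activates only the secondary hydroxyl (the tertiary one is too hindered), and SN2 displacement of the axial oxyphosphonium group by bromide along the equatorial trajectory should invert C3 to the equatorial bromide of the target.

Compound list
1 | 2,2-dimethylcyclopentan-1-one | CC1(C)CCCC1=O | starting material
2 | 5,5-dimethylcyclopent-2-en-1-one | CC1(C)CC=CC1=O | intermediate
3 | (R)-2,2-dimethyl-4-(4,4,5,5-tetramethyl-1,3,2-dioxaborolan-2-yl)cyclopentan-1-one | CC1(C)C[C@@H](B2OC(C)(C)C(C)(C)O2)CC1=O | intermediate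
4 | (R)-4-hydroxy-2,2-dimethylcyclopentan-1-one | CC1(C)C[C@@H](O)CC1=O | intermediate
5 | (R)-4-[(tert-butyldimethylsilyl)oxy]-2,2-dimethylcyclopentan-1-one | CC1(C)C[C@@H](O[Si](C)(C)C(C)(C)C)CC1=O | intermediate
6 | (4-bromophenoxy)(tert-butyl)dimethylsilane | CC(C)(C)[Si](C)(C)Oc1ccc(Br)cc1 | starting material
7 | [4-[(tert-butyldimethylsilyl)oxy]phenyl]lithium | [Li]c1ccc(O[Si](C)(C)C(C)(C)C)cc1 | intermediate
8 | (1R,4R)-4-[(tert-butyldimethylsilyl)oxy]-1-[4-[(tert-butyldimethylsilyl)oxy]phenyl]-2,2-dimethylcyclopentan-1-ol (expected major carbinol epimer) | CC1(C)C[C@@H](O[Si](C)(C)C(C)(C)C)C[C@]1(O)c2ccc(O[Si](C)(C)C(C)(C)C)cc2 | intermediate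
9 | 4-[(1R,4R)-4-[(tert-butyldimethylsilyl)oxy]-1-hydroxy-2,2-dimethylcyclopentyl]phenol (expected major carbinol epimer) | CC1(C)C[C@@H](O[Si](C)(C)C(C)(C)C)C[C@]1(O)c2ccc(O)cc2 | intermediate
10 | (R)-3-[(tert-butyldimethylsilyl)oxy]-5,5-dimethylspiro[5.5]undeca-7,10-diene-1,9-dione | CC1(C)C[C@@H](O[Si](C)(C)C(C)(C)C)CC(=O)C12C=CC(=O)C=C2 | intermediate
11 | (3R,6S)-3-[(tert-butyldimethylsilyl)oxy]-9-{[dimethoxy(methyl)silyl]oxy}-5,5-dimethylspiro[5.5]undeca-7,9-dien-1-one | CC1(C)C[C@@H](O[Si](C)(C)C(C)(C)C)CC(=O)[C@@]12C=CC(O[Si](C)(OC)OC)=CC2 | intermediate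
12 | (3R,6S)-3-[(tert-butyldimethylsilyl)oxy]-5,5-dimethylspiro[5.5]undec-7-ene-1,9-dione | CC1(C)C[C@@H](O[Si](C)(C)C(C)(C)C)CC(=O)[C@@]12C=CC(=O)CC2 | intermediate
13 | (3R,6S,9Z)-9-(bromomethylidene)-3-[(tert-butyldimethylsilyl)oxy]-5,5-dimethylspiro[5.5]undec-7-en-1-one | CC1(C)C[C@@H](O[Si](C)(C)C(C)(C)C)CC(=O)[C@@]12C=C/C(=C\Br)CC2 | intermediate
14 | (1S,3R,6S,9Z)-9-(bromomethylidene)-3-[(tert-butyldimethylsilyl)oxy]-1,5,5-trimethylspiro[5.5]undec-7-en-1-ol | CC1(C)C[C@@H](O[Si](C)(C)C(C)(C)C)C[C@](C)(O)[C@@]12C=C/C(=C\Br)CC2 | intermediate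
15 | (1S,3R,6S,9Z)-9-(bromomethylidene)-1,5,5-trimethylspiro[5.5]undec-7-ene-1,3-diol | CC1(C)C[C@@H](O)C[C@](C)(O)[C@@]12C=C/C(=C\Br)CC2 | intermediate
16 | (1S,6S,9Z)-9-(bromomethylidene)-1-hydroxy-1,5,5-trimethylspiro[5.5]undec-7-en-3-one | CC1(C)CC(=O)C[C@](C)(O)[C@@]12C=C/C(=C\Br)CC2 | intermediate
17 | (1S,3S,6S,9Z)-9-(bromomethylidene)-1,5,5-trimethylspiro[5.5]undec-7-ene-1,3-diol | CC1(C)C[C@H](O)C[C@](C)(O)[C@@]12C=C/C(=C\Br)CC2 | intermediate
18 | (1S,3R,6S,9Z)-3-bromo-9-(bromomethylidene)-1,5,5-trimethylspiro[5.5]undec-7-en-1-ol | CC1(C)C[C@@H](Br)C[C@](C)(O)[C@@]12C=C/C(=C\Br)CC2 | target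

Total step count: 12. Longest linear sequence: 12 steps (1 → 18); compound 6 enters in step 4.

Steps most likely to fail

Step 7. The olefination may show poor geometric selectivity, because C8–H and the C10 methylene flank the carbonyl almost symmetrically, and the two geometric isomers may co-elute. The fallback sets out from 12 and returns to the route at 13. A boron-Wittig olefination of 12 with lithiated bis(pinacolboryl)methane (CH2(Bpin)2, lithium 2,2,6,6-tetramethylpiperidide, THF, −78 → 0 °C) should give the configurationally stable alkenyl boronate (3R,6S,9Z)-3-[(tert-butyldimethylsilyl)oxy]-5,5-dimethyl-9-[(4,4,5,5-tetramethyl-1,3,2-dioxaborolan-2-yl)methylidene]spiro[5.5]undec-7-en-1-one F1. The bulky boryl group should make the geometric isomers easier to separate at this stage. Stereoretentive bromodeboronation of F1 (CuBr2, MeOH/H2O, rt → 50 °C) should then give 13.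

Step 6. The copper hydride may discriminate poorly between the two diastereotopic enone arms, or reduce both. The fallback sets out from 5 and returns at 12; it builds the spiro centre by a stereospecific shift, so ring A still arises by expansion of the cyclopentanol, and it bypasses steps 4 and 5 as well.
- Commercial 1,4-dioxaspiro[4.5]decan-8-one is condensed with 2,4,6-triisopropylbenzenesulfonohydrazide (MeOH, rt) to the hydrazone N'-(1,4-dioxaspiro[4.5]decan-8-ylidene)-2,4,6-tri(propan-2-yl)benzenesulfonohydrazide F2.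
- A Shapiro reaction (n-BuLi, 2.1 equiv, THF, −78 → 0 °C) gives (1,4-dioxaspiro[4.5]dec-7-en-8-yl)lithium F3. It is added to 5 at −78 °C, anti to the silyloxy group, to give (1R,4R)-4-[(tert-butyldimethylsilyl)oxy]-1-(1,4-dioxaspiro[4.5]dec-7-en-8-yl)-2,2-dimethylcyclopentan-1-ol F4; the minor carbinol epimer is removed by chromatography.
- Hydroxyl-directed epoxidation (VO(acac)2, t-BuOOH, CH2Cl2, 0 °C) should occur from the rotamer that keeps the CMe2 carbon out of the alkene plane, giving (1R,4R)-4-[(tert-butyldimethylsilyl)oxy]-2,2-dimethyl-1-[(1'R,6'S)-spiro[1,3-dioxolane-2,3'-[7]oxabicyclo[4.1.0]heptan]-6'-yl]cyclopentan-1-ol F5.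
- BF3·OEt2 (CH2Cl2, −78 °C) should open the tertiary C–O bond of the epoxide while the CMe2 carbon migrates anti to it (semipinacol rearrangement of a 2,3-epoxy alcohol, cyclopentanol → cyclohexanone). This gives (3R,6R,7R)-3-[(tert-butyldimethylsilyl)oxy]-7-hydroxy-5,5-dimethylspiro[5.5]undecane-1,9-dione 9-(ethane-1,2-diyl ketal) F6, with C6 fixed relative to C3.
- Mild aqueous acid (PPTS, acetone/H2O, 60 °C) should remove the ketal to give (3R,6R,7R)-3-[(tert-butyldimethylsilyl)oxy]-7-hydroxy-5,5-dimethylspiro[5.5]undecane-1,9-dione F7, which should lose water towards C8 under the same conditions to give 12.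

Step 12. E2 elimination from the axial oxyphosphonium ion (two antiperiplanar axial hydrogens), or capture of phosphorus by the syn-axial tertiary hydroxyl, may outrun substitution. The fallback sets out from 17 and returns at 18; it replaces the one-pot phosphorus activation by a two-stage sulfonate route. Selective mesylation of the secondary hydroxyl (MsCl, Et3N, CH2Cl2, −20 °C) gives the isolable axial mesylate (1S,3S,6S,9Z)-9-(bromomethylidene)-1-hydroxy-1,5,5-trimethylspiro[5.5]undec-7-en-3-yl methanesulfonate F8. Displacement with LiBr (DMF, 40 °C), where bromide acts as a nucleophile under salt-only, non-basic conditions, should then give 18 with inversion.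

Further compounds
F1 | step 7 | (3R,6S,9Z)-3-[(tert-butyldimethylsilyl)oxy]-5,5-dimethyl-9-[(4,4,5,5-tetramethyl-1,3,2-dioxaborolan-2-yl)methylidene]spiro[5.5]undec-7-en-1-one | CC1(C)C[C@@H](O[Si](C)(C)C(C)(C)C)CC(=O)[C@@]12C=C/C(=C\B3OC(C)(C)C(C)(C)O3)CC2
F2 | step 6 | N'-(1,4-dioxaspiro[4.5]decan-8-ylidene)-2,4,6-tri(propan-2-yl)benzenesulfonohydrazide | CC(C)c1cc(C(C)C)c(S(=O)(=O)NN=C2CCC3(CC2)OCCO3)c(C(C)C)c1
F3 | step 6 | (1,4-dioxaspiro[4.5]dec-7-en-8-yl)lithium | [Li]C1=CCC2(CC1)OCCO2
F4 | step 6 | (1R,4R)-4-[(tert-butyldimethylsilyl)oxy]-1-(1,4-dioxaspiro[4.5]dec-7-en-8-yl)-2,2-dimethylcyclopentan-1-ol | CC1(C)C[C@@H](O[Si](C)(C)C(C)(C)C)C[C@]1(O)C2=CCC3(OCCO3)CC2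
F5 | step 6 | (1R,4R)-4-[(tert-butyldimethylsilyl)oxy]-2,2-dimethyl-1-[(1'R,6'S)-spiro[1,3-dioxolane-2,3'-[7]oxabicyclo[4.1.0]heptan]-6'-yl]cyclopentan-1-ol | CC1(C)C[C@@H](O[Si](C)(C)C(C)(C)C)C[C@]1(O)[C@@]23O[C@@H]2CC4(OCCO4)CC3
F6 | step 6 | (3R,6R,7R)-3-[(tert-butyldimethylsilyl)oxy]-7-hydroxy-5,5-dimethylspiro[5.5]undecane-1,9-dione 9-(ethane-1,2-diyl ketal) | CC1(C)C[C@@H](O[Si](C)(C)C(C)(C)C)CC(=O)[C@@]12[C@H](O)CC3(OCCO3)CC2
F7 | step 6 | (3R,6R,7R)-3-[(tert-butyldimethylsilyl)oxy]-7-hydroxy-5,5-dimethylspiro[5.5]undecane-1,9-dione | CC1(C)C[C@@H](O[Si](C)(C)C(C)(C)C)CC(=O)[C@@]12[C@H](O)CC(=O)CC2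
F8 | step 12 | (1S,3S,6S,9Z)-9-(bromomethylidene)-1-hydroxy-1,5,5-trimethylspiro[5.5]undec-7-en-3-yl methanesulfonate | CC1(C)C[C@H](OS(C)(=O)=O)C[C@](C)(O)[C@@]12C=C/C(=C\Br)CC2
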